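Take the ratio of reagent to substrate as your measure: the flask has 0.949, the gamma run 0.479 and the delta run 1.92, with the substrate charge the same in each.

| flask | substrate | reagent | remark | time |
|---|---|---|---|---|
| gamma | 0.073 M | 0.035 M | run made earlier |  |
| delta | 0.073 M | 0.14 M | run made earlier |  |
| eta | 0.036 M | 0.0693 M | run made earlier |  |
| flask | 0.073 M | 0.0693 M |  | 10 h |

| run | time / h | mono adduct / % | substrate / % |
|---|---|---|---|
| gamma | 0.333 | 9.8 | 88.3 |
| gamma | 0.667 | 14.4 | 79.7 |
| gamma | 1.33 | 16.4 | 69.5 |
| gamma | 3.00 | 12.0 | 60.2 |
| gamma | 6.00 | 6.1 | 51.2 |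
| gamma | 12.0 | 2.5 | 51.6 |
| delta | 0.333 | 24.9 | 57.9 |
| delta | 0.667 | 25.8 | 38.1 |
| delta | 1.33 | 30.4 | 20.3 |
| delta | 3.00 | 21.2 | 5.5 |
| delta | 6.00 | 8.0 | 1.0 |
| delta | 12.0 | 3.9 | 0 |
| eta | 0.333 | 17.8 | 74.4 |
| eta | 0.833 | 26.0 | 51.3 |
| eta | 2.00 | 27.5 | 27.2 |
| eta | 5.00 | 13.8 | 7.6 |
| eta | 12.0 | 5.3 | 0 |

(scatter of a reading: 1 percentage point)

- the moment within 10 h at which there is most mono adduct
- the amount of mono adduct, in percent of the substrate charged, at that time

- the numbers in the tables scatter with a standard deviation of 1 percentage point

Look for the crossing where the making of mono adduct falls to its using: that moment is the peak. Read that peak as the highest reading of each run: 16.4 % of the substrate charged at 1.33 h in the gamma run, 30.4 % at 1.33 h in the delta run. From these two readings form the peak gain, the points of mono adduct won per unit of the natural log of the ratio: 10 points. The flask stands half of the way from gamma to delta on that scale, so commit to 23.3 % near 1.33 h. Your forecast gives 23 % at 1.3 h: “Interpolating gives a peak of about 23% near 1.3 h.” Count mine and yours as one estimate, since both interpolate between gamma and delta on a log scale, though you read the delta peak as about 29 % where I took its highest reading.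

The flask gives 24.6 % at 1.36 h.

    reagent + mono adduct ⇌ double product (K = 16.0 /M, k = 0.00721 /M/s)
    substrate + reagent → mono adduct (k = 0.00388 /M/s)
    mono adduct ⇌ isomer of the product (K = 26.0, k = 1.92 × 10⁻⁴ /s)

The flask's peak stands 1.3 points above the peak gain's figure, against a scatter of 1 point per reading. Apply the peak gain to the neighbour flask with ratio 1.64 and the same substrate charge: it gives 28.8 %, and that neighbour reaches 28.7 %. In the flask, mono adduct is made 1.22 times as fast as it is used at 0.890 h, each step taken net, and that ratio is down to 0.670 at 10.0 h. Between those times lies the peak, and at 10.0 h the flask holds 5.54 % mono adduct against 80.8 % isomer of the product.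

The readings are calculated for substances that don't exist; the scatter is artificial.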